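All runs were computed with constants of no real substance, and the scatter is random.

In the teal run the dissolved substrate read between 54% and 57% of the charge from 2.00 h to 15.0 h while target kept climbing, and the amber run levelled in the same place, so we read the solution as holding a steady share of the charge in these two runs.

| flask | solid substrate | partner | remark | time |
|---|---|---|---|---|
| amber | 0.049 M | 0.098 M | the very flask that is asked about, followed so far |  |
| teal | 0.049 M | 0.049 M | run made earlier |  |
| flask | 0.049 M | 0.0980 M |  | 20 h |

| run | time / h | target / % | dissolved substrate / % |
|---|---|---|---|
| amber | 0.250 | 0 | 28 |
| amber | 0.667 | 2 | 49 |
| amber | 1.50 | 4 | 57 |
| amber | 4.00 | 15 | 54 |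
| teal | 2.00 | 7 | 55 |
| teal | 5.00 | 9 | 57 |
| teal | 10.0 | 16 | 56 |
| teal | 15.0 | 24 | 54 |

(each reading ± 1.5 percentage points)

- percentages count the solid substrate that a species holds: one side product counts as two
- solid, in amounts per volume of the solution: solid substrate
- reactions considered so far: solid substrate <-> dissolved substrate; dissolved substrate + partner -> target; dissolved substrate + target -> side product; 2 partner -> homo dimer
- at the start none of the solid substrate is in solution
- dissolved substrate means what is dissolved; the solid is not counted in it

- amount of target at 20 h, in percent of the solid substrate charged
- concentration of dissolved substrate in solution at 2.0 h, in percent of saturation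
- the change that raises the amount of target at 20 h, in percent of the solid substrate charged most ("none" if none brings more than 2 percentage points) (summer / winter / autumn / none)
- amount of target at 20 h, in percent of the solid substrate charged, after winter

- summer: doubling the amount of partner, all else as stated
- winter: doubling the dissolution coefficient of the solid substrate, all else as stated
- autumn: doubling the solubility of the solid substrate, all else as stated

The bench rule we take from this: while the solution stays full, count target as made at a steady pace and draw a straight line. We take the full solution as 57.0% of the charge. In the amber run target read 15% at 4.00 h, which reads as a pace of 0.0375 /h in fractions of the charge. The line reaches 75.0% at 20 h, but the line has a border. The part of the charge not in solution is the reserve, and the reserve divided by the pace is the reserve time, 11.5 h. That is shorter than the time asked, the ratio being 0.575.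

Past the border we expect the solution to go unrefilled, so we count the fraction left and not the fraction made. We treat the fall as pseudo-first-order, with the same share of what is left going each hour, 0.0658 /h. By this estimate 32.5% stays dissolved at 20 h, so we reckon 67.5% gone on to target and side product together. Our target lies below that by the side product, which no reading shows.

The forecast gives 55% of target, 98% of saturation, summer as best and 55.3% after winter. On the side product it says: “Side product is not visible in the data, but I shade down a little”.

    solid substrate ⇌ dissolved substrate, rate k1*(cs1 - [dissolved substrate]) while solid is left; crystals form when [dissolved substrate] > cs1 (solubility = 28.0 mM, k = 8.20 × 10⁻⁴ /s)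
    dissolved substrate + partner → target (k = 2.50 × 10⁻⁴ /M/s)
    dissolved substrate + target → side product (k = 1.70 × 10⁻⁴ /M/s)
    2 partner → homo dimer (k = 4.10 × 10⁻⁵ /M/s)

The amber flask gives 49.5% of target at 20 h, less than the forecast, with 97.0% of saturation at 2.0 h, summer best with a gain of 20 percentage points, and 49.9% after winter. Target and side product together hold 67.0% at 20 h, of which side product is 17.5%. Against our reserve time of 11.5 h, this flask holds 3.58% solid substrate at 10.0 h and 0% at 20.0 h. For the neighbour charged with 0.20 M of solid substrate, we reckon the full solution as 14.0% of the charge and the pace as 0.00919 /h, so the reserve time comes to 93.6 h, longer than 20 h. The line then reckons 18.4% spent, and that neighbour holds 12.8% target and 5.17% side product. We reckon 67.6% of solid left, and it holds 68.3%.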